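**Assumption:** gibberellic acid (GA3, a fermentation product) is commercially available and is used as the advanced starting material, so this is a semisynthesis. GA8 is 2β-hydroxy-GA1, so only ring A needs reworking. The methyl ester is used to protect the C7 acid, because a free acid would interfere with the hydride, triflation and dihydroxylation steps.

**Retrosynthesis**
- GA8 (7) comes from hydrolysis of its methyl ester 6.
- Ester 6 comes from β-face cis-dihydroxylation of the Δ2-alkene 5. The C4→C10 lactone bridge shields the α face.
- Alkene 5 comes from Pd-formate reduction of the C2=C3 enol triflate 4.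
- Triflate 4 comes from 1,4-reduction and enolate triflation of enone 3, and 3 from oxidation of the GA3 methyl ester 2.
- No rings are formed. All of ring A–E and the lactone come from GA3, and only the ring-A 2β,3β-diol is built (C2 and C3 set in step 5).

**Step 1**
Reactants: 1 gibberellic acid (GA3)
Product: 2 GA3 methyl ester
Conditions: TMSCHN2, MeOH/PhH, 0 °C → rt
Reagents that add atoms: trimethylsilyldiazomethane, C[Si](C)(C)C=[N+]=[N-] (supplies the ester CH3)
Why: Diazomethane-type O-methylation of the carboxylic acid is chemoselective. It leaves the hindered tertiary 13-OH and the secondary 3-OH alone, and all stereocenters are untouched.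

**Step 2**
Reactants: 2 GA3 methyl ester
Product: 3 3-oxo-GA3 methyl ester (Δ1-3-ketone, an enone)
Conditions: Dess–Martin periodinane, NaHCO3, CH2Cl2, 0 °C → rt
Reagents that add atoms: none
Why: Dess–Martin oxidation of the allylic secondary alcohol is mild and non-acidic, so the tertiary 13-OH, the 16-ene and the lactone survive. The C3 stereocenter is removed, which is desirable because C2 and C3 are re-set later.

**Step 3**
Reactants: 3 enone
Product: 4 C2=C3 enol triflate (3-deoxy-3-OTf-Δ2, C1 now CH2)
Conditions: L-Selectride (2.2 equiv), THF, −78 °C; then PhNTf2, −78 °C → 0 °C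
Reagents that add atoms: N-phenyltriflimide, FC(F)(F)S(=O)(=O)N(c1ccccc1)S(=O)(=O)C(F)(F)F (adds Tf). L-Selectride, [Li+].CCC(C)[BH-](C(C)CC)C(C)CC, adds only H.
Why: Conjugate (1,4) hydride delivery to the enone, favoured because the C3 carbonyl is flanked by quaternary C4, generates the C2–C3 enolate regiospecifically, and PhNTf2 traps it as the vinyl triflate (regiospecific enolate trapping). The first equivalent of hydride only deprotonates the 13-OH. C1 becomes CH2, so no new stereocenter forms.

**Step 4**
Reactants: 4 enol triflate
Product: 5 Δ2-alkene, 3-deoxy-2,3-didehydro-GA1 methyl ester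
Conditions: Pd(OAc)2 (5 mol%), PPh3, Bu3N, HCO2H, DMF, 60 °C
Reagents that add atoms: none (formate supplies H)
Why: Pd-catalysed formate hydrogenolysis of the vinyl triflate (Cacchi-type reduction) replaces OTf with H. The hindered exocyclic 16-ene, the lactone and the ester are untouched, and no stereocenter is created.

**Step 5**
Reactants: 5 Δ2-alkene
Product: 6 GA8 methyl ester (2β,3β-diol)
Conditions: OsO4 (1.05 equiv), pyridine, CH2Cl2, −20 → 0 °C; then aq. NaHSO3, pyridine, rt
Reagents that add atoms: osmium tetroxide, O=[Os](=O)(=O)=O (its two oxygens end up in the diol); pyridine, c1ccncc1, is a ligand only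
Why: Upjohn/Criegee-type syn dihydroxylation. The α face of the C2=C3 alkene is blocked by the C4–C19(=O)–O–C10 lactone bridge, so OsO4 adds from the β face. This gives the cis 2β,3β-diol, which matches the target (C2 and C3 both β). Stoichiometric OsO4 at low temperature favours the less hindered ring-A cis-alkene over the bridged 1,1-disubstituted 16-ene.

**Step 6**
Reactants: 6 GA8 methyl ester
Product: 7 gibberellin A8
Conditions: Me3SnOH, 1,2-dichloroethane, 80 °C; then cold aq. KHSO4 to pH ≈ 3
Reagents that add atoms: trimethyltin hydroxide, C[Sn](C)(C)O (supplies the OH of the acid)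
Why: Me3SnOH cleaves methyl esters under near-neutral conditions, so the γ-lactone, the 16-ene and the 13-OH are spared. The 13-OH/16-ene unit is steviol-like and acid-sensitive, so the acid quench is brief and cold. No stereocenter is altered.

**Checks on the final route**
- **Target match:** the product 7 SMILES is identical to the target. It has the C19→C10 γ-lactone, the C7 acid, 13-OH, the 16-ene, and 2β-OH/3β-OH (cis, both opposite to the α lactone bridge).
- **Atom balance:** C19H22O6 (1) → C20H24O6 (2) → C20H22O6 (3) → C21H23F3O8S (4) → C20H24O5 (5) → C20H26O7 (6) → C19H24O7 (7).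
- **Stereocenters:** the seven centers C4, C5, C6, C8, C9, C10 and C13 are never touched, and C2 and C3 are set in step 5.

**Compound list**
1 | gibberellic acid (GA3) | C=C1C[C@]23C[C@@]1(O)CC[C@H]2[C@@]12C=C[C@H](O)[C@@](C)(C(=O)O1)[C@H]2[C@@H]3C(=O)O | starting material
2 | GA3 methyl ester | C=C1C[C@]23C[C@@]1(O)CC[C@H]2[C@@]12C=C[C@H](O)[C@@](C)(C(=O)O1)[C@H]2[C@@H]3C(=O)OC | intermediate
3 | 3-oxo-GA3 methyl ester (Δ1-3-ketone) | C=C1C[C@]23C[C@@]1(O)CC[C@H]2[C@@]12C=CC(=O)[C@@](C)(C(=O)O1)[C@H]2[C@@H]3C(=O)OC | intermediate
4 | Δ2-3-enol triflate methyl ester | C=C1C[C@]23C[C@@]1(O)CC[C@H]2[C@@]12CC=C(OS(=O)(=O)C(F)(F)F)[C@@](C)(C(=O)O1)[C@H]2[C@@H]3C(=O)OC | intermediate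
5 | 3-deoxy-2,3-didehydro-GA1 methyl ester (Δ2-alkene) | C=C1C[C@]23C[C@@]1(O)CC[C@H]2[C@@]12CC=C[C@@](C)(C(=O)O1)[C@H]2[C@@H]3C(=O)OC | intermediate
6 | GA8 methyl ester | C=C1C[C@]23C[C@@]1(O)CC[C@H]2[C@@]12C[C@H](O)[C@H](O)[C@@](C)(C(=O)O1)[C@H]2[C@@H]3C(=O)OC | intermediate
7 | gibberellin A8 | C=C1C[C@]23C[C@@]1(O)CC[C@H]2[C@@]12C[C@H](O)[C@H](O)[C@@](C)(C(=O)O1)[C@H]2[C@@H]3C(=O)O | target

**Total steps:** 6. **Longest linear sequence:** 6, from GA3.

**Three steps most likely to fail**
1. **Step 5 (chemoselective OsO4):** the exocyclic 16-ene may also be dihydroxylated, or the β-face selectivity may erode.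
   - Fallback: avoid alkene differentiation. Treat enone 3 with L-Selectride, trap the enolate in situ with Davis oxaziridine to give the 2β-hydroxy-3-ketone (β-face attack, equatorial 2β-OH), then reduce the ketone to the axial 3β-OH (bulky hydride, or reduce then Mitsunobu inversion).
2. **Step 3 (reduction/triflation in the presence of the free 13-alkoxide and ester):** O-triflation of the tertiary alkoxide or over-reduction of the ester could occur.
   - Fallback: convert enone 3 to its tosylhydrazone and apply catecholborane/NaOAc reductive transposition (Kabalka) to give the Δ2-alkene 5 directly, with no triflate.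
3. **Step 6 (ester cleavage without opening the lactone or epimerizing C6):** Me3SnOH may be sluggish on the hindered C7 ester, or the lactone may open.
   - Fallback: carry a 2-(trimethylsilyl)ethyl ester from step 1 instead of the methyl ester and remove it with TBAF under non-hydrolytic conditions.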